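All runs are simulated for substances that don't exist.

Our vessel is closed, stirred and isothermal, and product shows up in it late.

| setting | south-east | south | zeta | gamma |
|---|---|---|---|---|
| substrate | 0.030 M | 0.14 M | 0.050 M | 0.20 M |
| reagent | 0.80 equiv | 0.80 equiv | 0.800 equiv | 0.800 equiv |
| remark | run made earlier | run made earlier |  |  |
| time |  |  | 4.0 h | 4.0 h |

| south-east: time / h | south-east: product / % | south: time / h | south: product / % |
|---|---|---|---|
| 0.500 | 0 | 0.250 | 0 |
| 1.00 | 0 | 0.417 | 0 |
| 1.50 | 5 | 0.833 | 5 |
| 2.50 | 5 | 1.33 | 6 |
| 3.00 | 11 | 3.00 | 24 |

(standard deviation of a reading: 2 percentage points)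

- what was read earlier has a scatter of 2 percentage points, one standard deviation
- where the amount of substrate changes, what is given in equivalents or mol% on it follows

- which one finishes higher in amount of product, in percent of the substrate charged ("neither" within 2 percentage points) (zeta / gamma / neither)
- amount of product at the end, in percent of the substrate charged, zeta
- amount of product at the end, in percent of the substrate charged, gamma

A late, rising curve is poorly told by one rate, so we count doublings of the clock. The south run gives the exponent m in product ∝ time^m:

m = ln(24 % / 6 %) / ln(3.00 h / 1.33 h) = 1.70

G = 2^m = 3.26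

We call G the clock gain, the factor by which the product percentage grows when the time doubles with the charges held, as read from the south run.

But the south-east run, read the same way, gives another exponent:

m' = ln(11 % / 5 %) / ln(3.00 h / 1.50 h) = 1.14

Both rest on small readings with a scatter of 2 percentage points. Yet the step from 3.00 h to 4.0 h is less than one doubling, so the factor is 1.63 with m and 1.39 with m'. We keep m, from the run with the higher last reading.

For concentration at equal equivalents of reagent, the two last readings give the exponent n:

n = ln(24 % / 11 %) / ln(0.14 M / 0.030 M) = 0.506

zeta, our estimate: 23.3 %

gamma, our estimate: 46.9 %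

Could the reagent stop gamma first? If each product takes one reagent, the charge allows 80.0 percent, which is more than our estimate.

The forecast says gamma, with 21 % for zeta and 44 % for gamma, each a little under ours, and it warns of “the extrapolation of an accelerating curve from noisy points”.

The flasks give gamma, with 18.3 % for zeta and 40.2 % for gamma, so the forecast stands.

    substrate → intermediate A (k = 0.550 /h)
    reagent + intermediate A ⇌ intermediate B (K = 3.20 /M, k = 18.0 /M/h)
    reagent + intermediate B → intermediate C (k = 1.00 /M/h)
    intermediate B → product (k = 2.40 /h)
    intermediate C ⇌ intermediate D (K = 18.0, k = 0.0370 /h)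
    intermediate C ⇌ intermediate E (K = 9.00, k = 0.190 /h)
    reagent ⇌ dormant form (K = 0.930, k = 5.40 /h)

In zeta, substrate fed intermediate A, which at 4.00 h held 68.1 % against 18.3 % product. Product came out of zeta through intermediate B, and stood at 71.4 % after 40.0 h. Zeta's gain from 2.00 h to 4.00 h was 2.72, less than G. Zeta's figure moves by 5 points at 3.13 h or 4.93 h with the amounts held, or at 0.557 equiv or 1.07 equiv of reagent with the time and other amounts held.

Now read zeta at 1.0 h, a quarter of its time, which is two doublings back. G gives 1.72 %. The flask gives 1.92 %.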